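The route rests on cutting the C3–C4 bond of the γ-lactone ring (O1, C2 carbonyl, C3, C4, C5). That bond joins two carbons that each sit α to an acyl carbon (C2 and the C4 carboxyl), a pairing that ordinary enolate alkylation cannot forge directly, whereas the C5 oxygen can carry a diazoacetate. A chiral dirhodium carboxamidate turns this ester into a carbene that inserts into a benzylic C–H bond, so one operation closes the lactone, makes C3–C4 and sets C4 cis to the C5 chain. The precursor is the diazoacetate of an (S)-1-(4-methoxyphenyl)alkan-2-ol whose anisyl ring is a latent C4 carboxyl and whose chain ketone is masked as a dioxolane.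

Key step: step 9

Remark: the matched catalyst in step 9 is assumed to be the enantiomer that gives 4R-configured 4-aryl-γ-butyrolactones from achiral 2-arylethyl diazoacetates, taken here as Rh2(4S-MPPIM)4; the cis target is (4S,5S) in lactone locants, and the descriptor at C4 changes from R (aryl) to S (carboxyl) by priority only.

Step 1
Reactants: 1 pentadecanolide; 2 N,O-dimethylhydroxylamine hydrochloride; 3 methylmagnesium bromide
Product: 5 16-hydroxyhexadecan-2-one, via hydroxy Weinreb amide 4 (not isolated)
Conditions: 2 (1.5 equiv), i-PrMgCl (3.0 equiv), THF, −20 → 0 °C; then 3 (3 equiv), 0 °C → rt; aq. NH4Cl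
Reagents that add atoms: methylmagnesium bromide, C[Mg]Br (N,O-dimethylhydroxylamine hydrochloride, CNOC.Cl, contributes only to intermediate 4)
Why: Weinreb ketone synthesis in one flask: the chloromagnesium amide opens the unstrained macrolactone by acyl substitution, and the N-methoxy amide takes up one MeMgBr as a stable five-membered magnesium chelate that collapses to the methyl ketone only on quench, so over-addition to a tertiary alcohol is avoided.

Step 2
Reactants: 5 16-hydroxyhexadecan-2-one; 6 ethylene glycol
Product: 7 14-(2-methyl-1,3-dioxolan-2-yl)tetradecan-1-ol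
Conditions: 6 (5 equiv), p-TsOH·H2O (cat.), toluene, reflux, Dean–Stark
Reagents that add atoms: ethylene glycol, OCCO
Why: Acid-catalysed ketalisation driven by azeotropic removal of water, the excess diol ensuring that the ketone ends as the five-membered dioxolane and not as a mixed ketal with the substrate's own primary hydroxyl.

Step 3
Reactants: 7 14-(2-methyl-1,3-dioxolan-2-yl)tetradecan-1-ol
Product: 8 14-(2-methyl-1,3-dioxolan-2-yl)tetradecanal
Conditions: TEMPO (10 mol%), PhI(OAc)2 (1.1 equiv), CH2Cl2, rt
Reagents that add atoms: none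
Why: Oxoammonium (TEMPO) oxidation with PhI(OAc)2 as terminal oxidant stops at the aldehyde in the absence of water, and the weakly acidic anhydrous medium leaves the dioxolane untouched.

Step 4
Reactants: 8 14-(2-methyl-1,3-dioxolan-2-yl)tetradecanal; 9 trimethylsulfonium iodide
Product: 10 racemic 2-methyl-2-[13-(oxiran-2-yl)tridecyl]-1,3-dioxolane
Conditions: 9 (1.3 equiv), n-BuLi (1.2 equiv), THF, −10 → 0 °C; then 8, −10 °C → rt
Reagents that add atoms: trimethylsulfonium iodide, C[S+](C)C.[I-]
Why: Corey–Chaykovsky epoxidation: the non-stabilised sulfonium ylide adds to the aldehyde and the betaine closes by intramolecular displacement of Me2S, giving the terminal epoxide as a racemate, which is intended at this stage.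

Step 5
Reactants: 10 racemic 2-methyl-2-[13-(oxiran-2-yl)tridecyl]-1,3-dioxolane
Product: 11 2-methyl-2-{13-[(2S)-oxiran-2-yl]tridecyl}-1,3-dioxolane
Conditions: (S,S)-(salen)Co(OAc) (0.5–1 mol%; salen = N,N'-bis(3,5-di-tert-butylsalicylidene)cyclohexane-1,2-diaminate, trivalent cobalt, made from divalent (S,S)-(salen)Co with AcOH/air), H2O (0.55 equiv), THF (minimal), 0 °C → rt
Reagents that add atoms: none
Why: Hydrolytic kinetic resolution of a terminal epoxide: the chiral (salen)Co(OAc) catalyst is expected to hydrolyse the R epoxide far faster than the S epoxide, so the S epoxide that becomes C5 of the target should be recovered (at most half of the material) in high enantiomeric purity and separated from the polar diol by chromatography.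

Step 6
Reactants: 11 2-methyl-2-{13-[(2S)-oxiran-2-yl]tridecyl}-1,3-dioxolane; 12 4-methoxyphenylmagnesium bromide (commercial THF solution)
Product: 13 (2S)-1-(4-methoxyphenyl)-15-(2-methyl-1,3-dioxolan-2-yl)pentadecan-2-ol
Conditions: 12 (1.5 equiv), CuI (copper monoiodide, 10 mol%), THF, −30 → 0 °C; aq. NH4Cl
Reagents that add atoms: 4-methoxyphenylmagnesium bromide, COc1ccc([Mg]Br)cc1
Why: Copper-catalysed epoxide opening by an aryl Grignard reagent, an SN2 attack at the unsubstituted carbon that leaves the stereocenter untouched, so the S carbinol carries over unchanged.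

Step 7
Reactants: 13 (2S)-1-(4-methoxyphenyl)-15-(2-methyl-1,3-dioxolan-2-yl)pentadecan-2-ol; 14 bromoacetyl bromide
Product: 15 (2S)-1-(4-methoxyphenyl)-15-(2-methyl-1,3-dioxolan-2-yl)pentadecan-2-yl bromoacetate
Conditions: 14 (1.3 equiv), pyridine (1.5 equiv), CH2Cl2, 0 °C
Reagents that add atoms: bromoacetyl bromide, BrCC(Br)=O
Why: Acylation of the secondary alcohol by the acid bromide (far more reactive than the alkyl bromide end), with pyridine taking up HBr so that the dioxolane never meets free acid.

Step 8
Reactants: 15 (2S)-1-(4-methoxyphenyl)-15-(2-methyl-1,3-dioxolan-2-yl)pentadecan-2-yl bromoacetate; 16 N,N'-ditosylhydrazine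
Product: 17 (2S)-1-(4-methoxyphenyl)-15-(2-methyl-1,3-dioxolan-2-yl)pentadecan-2-yl diazoacetate
Conditions: 16 (2 equiv), DBU (5 equiv), THF, 0 °C
Reagents that add atoms: N,N'-ditosylhydrazine, Cc1ccc(cc1)S(=O)(=O)NNS(=O)(=O)c1ccc(C)cc1
Why: Diazoacetate formation from a bromoacetate: the ditosylhydrazine anion displaces bromide and DBU then induces loss of two sulfinate groups, which delivers the diazo ester at 0 °C without acid or a diazo-transfer reagent.

Step 9
Reactants: 17 (2S)-1-(4-methoxyphenyl)-15-(2-methyl-1,3-dioxolan-2-yl)pentadecan-2-yl diazoacetate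
Product: 18 (4R,5S)-4-(4-methoxyphenyl)-5-[13-(2-methyl-1,3-dioxolan-2-yl)tridecyl]dihydrofuran-2(3H)-one (aryl and chain cis)
Conditions: Rh2(4S-MPPIM)4 (1–2 mol%; MPPIM = methyl 2-oxo-1-(3-phenylpropanoyl)imidazolidine-4-carboxylate), CH2Cl2, reflux, 17 added by syringe pump over ca. 8 h
Reagents that add atoms: none
Why: The carboxamidate-bridged dirhodium catalyst displaces N2 from the diazo carbon to give an electrophilic metal carbene, and this carbon takes up a benzylic C4–H bond through a single three-membered C–H–C array in which hydride shift runs ahead of C–C bonding, without a free intermediate, so C3–C4 forms directly. The closest known reaction type is the chiral dirhodium carboxamidate-catalysed intramolecular C–H insertion of 2-arylethyl and secondary alkyl diazoacetates to γ-butyrolactones. The lactone ring closes in the 1,5 mode: the carbene carbon (C3) bonds to the fifth atom of the array C3–C2–O1–C5–C4 via a six-membered transition state that contains the migrating hydrogen, which is preferred over the four-membered (C5–H) and six-membered (second chain CH2) alternatives. The new C4 stereocenter results from which of the two diastereotopic benzylic hydrogens is replaced; the chiral ligand shell decides this, and the 4S catalyst is paired with the fixed 5S centre as the matched case so that the anisyl group should end cis to the chain (4R,5S). The step needs site selectivity for the benzylic CH2 over the first chain CH2, the C5–H and the arene π system; the para-methoxy group makes the benzylic hydrogens the most hydridic ones, the matched catalyst directs the carbene to that arm, and the electron-rich carboxamidate ligands make the carbene too mild for aromatic cycloaddition (Buchner reaction), while slow addition keeps carbene dimerisation down.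

Step 10
Reactants: 18 (4R,5S)-4-(4-methoxyphenyl)-5-[13-(2-methyl-1,3-dioxolan-2-yl)tridecyl]dihydrofuran-2(3H)-one
Product: 19 (2S,3S)-2-[13-(2-methyl-1,3-dioxolan-2-yl)tridecyl]-5-oxotetrahydrofuran-3-carboxylic acid (cis)
Conditions: RuCl3·xH2O (5 mol%), NaIO4 (ca. 15 equiv), CCl4/MeCN/aq. phosphate buffer (pH 6–7), rt; work-up at pH 3–4 (citric acid)
Reagents that add atoms: sodium periodate, [Na+].[O-]I(=O)(=O)=O (oxygen delivered through RuO4); water, O
Why: Oxidative degradation of an electron-rich arene by catalytic RuO4: the ring is consumed down to the ipso carbon, which stays on C4 as the carboxyl group, so no bond at either stereocenter is broken and the cis relationship is retained, while the near-neutral buffer is meant to preserve the dioxolane.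

Step 11
Reactants: 19 (2S,3S)-2-[13-(2-methyl-1,3-dioxolan-2-yl)tridecyl]-5-oxotetrahydrofuran-3-carboxylic acid; 20 methyl magnesium carbonate; 21 formaldehyde
Product: 23 (2S,3S)-4-methylene-2-[13-(2-methyl-1,3-dioxolan-2-yl)tridecyl]-5-oxotetrahydrofuran-3-carboxylic acid, via lactone malonic diacid 22 (not isolated)
Conditions: MeOMgOCO2Me (2 M in DMF, excess), 130–135 °C; brief cold dilute HCl/CH2Cl2 work-up; crude 22, then 37% aq. HCHO, PhNHMe, NaOAc, AcOH, rt
Reagents that add atoms: formaldehyde, C=O (methyl magnesium carbonate, CO[Mg]OC(=O)OC, adds only the carboxyl of intermediate 22, lost again as CO2)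
Why: Carboxylation of the lactone α-carbon with methyl magnesium carbonate through a magnesium-chelated enolate, followed by decarboxylative Mannich methylenation of the malonic acid-type intermediate with formaldehyde and a secondary amine; the C4 carboxylate is inert to both operations, C4 and C5 are not deprotonated, and any ketal lost in the acidic work-up converges in step 12.

Step 12
Reactants: 23 (2S,3S)-4-methylene-2-[13-(2-methyl-1,3-dioxolan-2-yl)tridecyl]-5-oxotetrahydrofuran-3-carboxylic acid
Product: 24 allo-pertusaric acid, (2S,3S)-4-methylene-5-oxo-2-(14-oxopentadecyl)tetrahydrofuran-3-carboxylic acid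
Conditions: 1 M HCl, THF, rt
Reagents that add atoms: water, O
Why: Acid-catalysed ketal hydrolysis, the oxocarbenium ion being trapped by water; the α-methylene lactone and the carboxylic acid are stable to dilute aqueous acid at room temperature, so the methyl ketone is unveiled last.

Compound list
1 | pentadecanolide (oxacyclohexadecan-2-one) | O=C1CCCCCCCCCCCCCCO1 | starting material
2 | N,O-dimethylhydroxylamine hydrochloride | CNOC.Cl | starting material
3 | methylmagnesium bromide | C[Mg]Br | starting material
4 | 15-hydroxy-N-methoxy-N-methylpentadecanamide (hydroxy Weinreb amide, not isolated) | CON(C)C(=O)CCCCCCCCCCCCCCO | intermediate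
5 | 16-hydroxyhexadecan-2-one | CC(=O)CCCCCCCCCCCCCCO | intermediate
6 | ethylene glycol | OCCO | starting material
7 | 14-(2-methyl-1,3-dioxolan-2-yl)tetradecan-1-ol | CC1(CCCCCCCCCCCCCCO)OCCO1 | intermediate
8 | 14-(2-methyl-1,3-dioxolan-2-yl)tetradecanal | CC1(CCCCCCCCCCCCCC=O)OCCO1 | intermediate
9 | trimethylsulfonium iodide | C[S+](C)C.[I-] | starting material
10 | racemic 2-methyl-2-[13-(oxiran-2-yl)tridecyl]-1,3-dioxolane | CC1(CCCCCCCCCCCCCC2CO2)OCCO1 | intermediate
11 | 2-methyl-2-{13-[(2S)-oxiran-2-yl]tridecyl}-1,3-dioxolane | CC1(CCCCCCCCCCCCC[C@H]2CO2)OCCO1 | intermediate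
12 | 4-methoxyphenylmagnesium bromide | COc1ccc([Mg]Br)cc1 | starting material
13 | (2S)-1-(4-methoxyphenyl)-15-(2-methyl-1,3-dioxolan-2-yl)pentadecan-2-ol | O[C@@H](CCCCCCCCCCCCCC1(C)OCCO1)Cc1ccc(OC)cc1 | intermediate
14 | bromoacetyl bromide | BrCC(Br)=O | starting material
15 | (2S)-1-(4-methoxyphenyl)-15-(2-methyl-1,3-dioxolan-2-yl)pentadecan-2-yl bromoacetate | BrCC(=O)O[C@@H](CCCCCCCCCCCCCC1(C)OCCO1)Cc1ccc(OC)cc1 | intermediate
16 | N,N'-ditosylhydrazine | Cc1ccc(cc1)S(=O)(=O)NNS(=O)(=O)c1ccc(C)cc1 | starting material
17 | (2S)-1-(4-methoxyphenyl)-15-(2-methyl-1,3-dioxolan-2-yl)pentadecan-2-yl diazoacetate | [N-]=[N+]=CC(=O)O[C@@H](CCCCCCCCCCCCCC1(C)OCCO1)Cc1ccc(OC)cc1 | intermediate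
18 | (4R,5S)-4-(4-methoxyphenyl)-5-[13-(2-methyl-1,3-dioxolan-2-yl)tridecyl]dihydrofuran-2(3H)-one (cis) | C1C(=O)O[C@@H](CCCCCCCCCCCCCC2(C)OCCO2)[C@H]1c3ccc(OC)cc3 | intermediate
19 | (2S,3S)-2-[13-(2-methyl-1,3-dioxolan-2-yl)tridecyl]-5-oxotetrahydrofuran-3-carboxylic acid (cis) | C1C(=O)O[C@@H](CCCCCCCCCCCCCC2(C)OCCO2)[C@H]1C(=O)O | intermediate
20 | methyl magnesium carbonate | CO[Mg]OC(=O)OC | starting material
21 | formaldehyde (37% aqueous) | C=O | starting material
22 | (2S,3S)-2-[13-(2-methyl-1,3-dioxolan-2-yl)tridecyl]-5-oxotetrahydrofuran-3,4-dicarboxylic acid (C4 of this name unassigned, not isolated) | OC(=O)C1C(=O)O[C@@H](CCCCCCCCCCCCCC2(C)OCCO2)[C@H]1C(=O)O | intermediate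
23 | (2S,3S)-4-methylene-2-[13-(2-methyl-1,3-dioxolan-2-yl)tridecyl]-5-oxotetrahydrofuran-3-carboxylic acid | C=C1C(=O)O[C@@H](CCCCCCCCCCCCCC2(C)OCCO2)[C@H]1C(=O)O | intermediate
24 | allo-pertusaric acid, (2S,3S)-4-methylene-5-oxo-2-(14-oxopentadecyl)tetrahydrofuran-3-carboxylic acid | C=C1C(=O)O[C@@H](CCCCCCCCCCCCCC(C)=O)[C@H]1C(=O)O | target

Total step count: 12. Longest linear sequence: 12 steps (1 to 24, fully linear).

Steps most likely to fail

Step 9. The discrimination between the two benzylic hydrogens may be eroded or reversed if the catalyst–substrate pairing is not the matched one, which would give the trans lactone, and insertion into the first chain CH2 or attack on the arene may compete. The enantiomeric catalyst is the first check. The fallback replaces catalyst control of C4 by substrate control; it sets out from 17 and returns at 18. Diazo decomposition with achiral Rh2(cap)4 (dirhodium tetracaprolactamate) in refluxing CH2Cl2 should still give the 1,5-insertion product, now as (5S)-4-(4-methoxyphenyl)-5-[13-(2-methyl-1,3-dioxolan-2-yl)tridecyl]dihydrofuran-2(3H)-one as a mixture of C4 epimers F1. α-Selenenylation (LDA, THF, −78 °C; PhSeBr) would give (5S)-4-(4-methoxyphenyl)-5-[13-(2-methyl-1,3-dioxolan-2-yl)tridecyl]-3-(phenylselanyl)dihydrofuran-2(3H)-one F2. Oxidation (H2O2, pyridine, CH2Cl2, 0 °C) and selenoxide syn-elimination would erase C4 in (5S)-4-(4-methoxyphenyl)-5-[13-(2-methyl-1,3-dioxolan-2-yl)tridecyl]furan-2(5H)-one F3. Hydrogenation (H2, Rh/Al2O3 or Pd/C, EtOAc) should then add hydrogen to the face opposite the C5 chain and so place the aryl group cis, giving 18.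

Step 10. The dioxolane may be lost by hydrolysis or oxidative attack while the arene is degraded, and the buffer may slow RuO4 so that ring cleavage stays incomplete. The fallback changes the protecting-group order; it sets out from 18 and returns at 19. The ketal is removed first (1 M HCl, THF, rt) to give (4R,5S)-4-(4-methoxyphenyl)-5-(14-oxopentadecyl)dihydrofuran-2(3H)-one F4, whose free ketone is inert to RuO4. Unbuffered RuCl3/NaIO4 (CCl4/MeCN/H2O) then gives (2S,3S)-5-oxo-2-(14-oxopentadecyl)tetrahydrofuran-3-carboxylic acid F5. The ketone is masked again with 1,2-bis(trimethylsilyloxy)ethane and catalytic TMSOTf (CH2Cl2, −78 → −20 °C; aqueous work-up cleaves the transient silyl ester) to give 19.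

Step 11. Prolonged heating with the basic magnesium reagent may epimerise C4 toward the more stable trans acid, and carboxylation may stay incomplete. The fallback is a low-temperature methylenation; it sets out from 19 and returns at 23. The carboxylate/lactone enolate dianion (LiHMDS, 2.3 equiv, THF, −78 °C), in which the carboxylate shields C4 from deprotonation, is trapped with CH2=NMe2+ I− (Eschenmoser's salt) to give (2S,3S)-4-[(dimethylamino)methyl]-2-[13-(2-methyl-1,3-dioxolan-2-yl)tridecyl]-5-oxotetrahydrofuran-3-carboxylic acid F6. Quaternisation (MeI, NaHCO3, MeOH, rt) gives the trimethylammonium iodide of this acid F7, which should eliminate trimethylamine under the same bicarbonate conditions to give 23.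

Further compounds
F1 | step 9 | (5S)-4-(4-methoxyphenyl)-5-[13-(2-methyl-1,3-dioxolan-2-yl)tridecyl]dihydrofuran-2(3H)-one, mixture of C4 epimers | C1C(=O)O[C@@H](CCCCCCCCCCCCCC2(C)OCCO2)C1c3ccc(OC)cc3
F2 | step 9 | (5S)-4-(4-methoxyphenyl)-5-[13-(2-methyl-1,3-dioxolan-2-yl)tridecyl]-3-(phenylselanyl)dihydrofuran-2(3H)-one | O=C1O[C@@H](CCCCCCCCCCCCCC2(C)OCCO2)C(c3ccc(OC)cc3)C1[Se]c4ccccc4
F3 | step 9 | (5S)-4-(4-methoxyphenyl)-5-[13-(2-methyl-1,3-dioxolan-2-yl)tridecyl]furan-2(5H)-one | O=C1O[C@@H](CCCCCCCCCCCCCC2(C)OCCO2)C(c3ccc(OC)cc3)=C1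
F4 | step 10 | (4R,5S)-4-(4-methoxyphenyl)-5-(14-oxopentadecyl)dihydrofuran-2(3H)-one | C1C(=O)O[C@@H](CCCCCCCCCCCCCC(C)=O)[C@H]1c2ccc(OC)cc2
F5 | step 10 | (2S,3S)-5-oxo-2-(14-oxopentadecyl)tetrahydrofuran-3-carboxylic acid | C1C(=O)O[C@@H](CCCCCCCCCCCCCC(C)=O)[C@H]1C(=O)O
F6 | step 11 | (2S,3S)-4-[(dimethylamino)methyl]-2-[13-(2-methyl-1,3-dioxolan-2-yl)tridecyl]-5-oxotetrahydrofuran-3-carboxylic acid | CN(C)CC1C(=O)O[C@@H](CCCCCCCCCCCCCC2(C)OCCO2)[C@H]1C(=O)O
F7 | step 11 | trimethylammonium iodide of F6, {[(4S,5S)-4-carboxy-5-[13-(2-methyl-1,3-dioxolan-2-yl)tridecyl]-2-oxotetrahydrofuran-3-yl]methyl}trimethylammonium iodide | C[N+](C)(C)CC1C(=O)O[C@@H](CCCCCCCCCCCCCC2(C)OCCO2)[C@H]1C(=O)O.[I-]
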